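The numbers are assumed; the run is a simulation.

The number to start from is 1.1: at balance, the dormant form stands at that many times the free electrophile.

electrophile 0.30 M; time 5.0 d

- the equivalents of nucleophile at which the part of the electrophile that has reacted at 5.0 d is just 70%

"Reacted" is taken here as no longer free, so the dormant form counts as used.

1. electrophile ⇌ dormant form (K3 = 1.1, k3 = 0.080 h⁻¹)
This balance relaxes with half-life 0.189 d, far shorter than the run of 5.0 d, so it holds at the end. The free electrophile wanted then is 0.0900 M, which with its dormant form makes 0.189 M. The other steps must therefore remove 0.111 M.

2. electrophile + nucleophile → acid set free + target (k1 = 0.18 L mol⁻¹ h⁻¹)
nucleophile + acid set free ⇌ protonated nucleophile, settled at all times (K2 = 1800 L mol⁻¹)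
Each target uses one nucleophile and sets free one acid, which takes a second nucleophile: at 0.150 M free nucleophile, protonated nucleophile stands at 270 times the free acid. Nucleophile is thus the limiting reagent, at two per target.

3. The charge that pays for this is 0.740 equivalents. This is the stopping charge: twice the part of the electrophile charged that is neither free nor dormant once, in this count, two nucleophiles per target have taken up the charge.

4. electrophile + acid set free → side product (k4 = 0.17 L mol⁻¹ h⁻¹)
With nucleophile taken at the electrophile's charge, the step to target, slowed by the free share of electrophile, runs on a scale of 1.62 d, shorter than the run, so this reckoning takes that end state as reached within the run. The side step removes electrophile together with free acid, so it spends no nucleophile and lets protonated nucleophile give some back, which this reckoning leaves unsized.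

The forecast gives 1.44 equiv, since “each electrophile converted ties up about two nucleophiles”, while this reckoning commits to 0.740 equivalents.

The simulation gives 0.663 equiv.

In that flask the step to target ran while nucleophile stood, with 71% of its turnover behind it at 1.00 d and 65.7% of the electrophile used at 1.25 d. With 3.31% of the charged nucleophile free at 5.00 d, the side step was still running, half of its turnover up to then having come by 3.71 d. The stopping charge is 1.12 times the charge found. For the flask with twice that nucleophile, which reached 83.4%, the stopping charge for that part is 1.30 equivalents against 1.33 equiv charged.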